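The runs were generated by integration for an exercise; the scatter is artificial.

You want the left-handed product in this flask at 4.0 d, and the change that raises it most.

in all of them: added ligand 1.9 mM
- Monday's: left-handed substrate 0.050 M; right-handed substrate 0.050 M; solid reagent 0.15 M; catalyst 1 mM; the very flask that is asked about, followed so far
- Tuesday's: left-handed substrate 0.025 M; right-handed substrate 0.025 M; solid reagent 0.15 M; catalyst 1 mM; run made earlier
- flask: left-handed substrate 0.050 M; right-handed substrate 0.050 M; solid reagent 0.150 M; catalyst 1.0 mM; time 4.0 d

Monday's run (percent of the left-handed substrate and right-handed substrate together charged)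

| time / h | left-handed product / % | left-handed substrate / % |
|---|---|---|
| 3.00 | 0.9 | 50.2 |
| 10.0 | 2.2 | 48.2 |
| 15.0 | 2.5 | 46.9 |
| 25.0 | 8.7 | 42.0 |
| 40.0 | 9.3 | 40.8 |
| 50.0 | 10.5 | 38.7 |

Tuesday's run (percent of the left-handed substrate and right-handed substrate together charged)

| time / d | left-handed product / % | left-handed substrate / % |
|---|---|---|
| 0.625 | 4.9 | 47.0 |
| 1.25 | 7.7 | 43.4 |
| 2.08 | 12.5 | 36.5 |
| 2.50 | 15.8 | 34.4 |
| 3.00 | 17.5 | 33.7 |
| 4.00 | 22.0 | 28.8 |

(scatter of a reading: 1 percentage point)

- how much left-handed product there is at 4.0 d, in percent of the left-handed substrate and right-handed substrate together charged
- the change that raises the amount of left-handed product at 4.0 d, in percent of the left-handed substrate and right-handed substrate together charged most ("none" if none brings more than 2 percentage points) (cedar / larch / birch / none)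
- amount of left-handed product at 4.0 d, in percent of the left-handed substrate and right-handed substrate together charged, after cedar

- cedar: doubling the solubility of the solid reagent, all else as stated
- larch: doubling the amount of catalyst, all else as stated
- birch: doubling the dissolution coefficient of the solid reagent, all else as stated

- catalyst is single-handed; left-handed substrate and right-handed substrate are mirror images of each other, charged as a racemate, each of them at the stated concentration
- as a solid, counted per litre of solution: solid reagent
- at the start none of the solid reagent is in solution

Compare the runs at one time. At 50.0 h, Monday's run holds 38.7% left-handed substrate. At 2.08 d, Tuesday's run, charged at half the concentration, holds 36.5%. They differ by 2.2 percentage points, and each reading scatters by 1 point. So I read the percentage as falling at about the same pace at either charge. That is pseudo-first-order behaviour, and one half-life can carry the reckoning.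

Tuesday's run falls from its charge to 28.8% in 4.00 d. That gives 5.03 d, the working half-life: the time in which the left-handed substrate present falls by half. It is a reading, and it averages over any slow start.

By my reckoning, this flask has 0.796 half-lives behind it at 4.0 d, which gives 21.2% left-handed product. Doubling the rate doubles that count and gives 33.4%. I expect this from cedar, if the dissolved reagent sits near its solubility. Birch should change little, since any slow start seems short: Tuesday's first reading, at 0.625 d, already shows the substrate falling. Larch takes the catalyst to 2.00 mM, above the 1.9 mM of added ligand. If the ligand holds catalyst, I expect the free catalyst to more than double, so I choose larch.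

The forecast gives 19.5%, and 32% after cedar, with cedar as its choice: “Cedar is the expected best.”

The flask gives 21.5%, and 34.1% after cedar. The best change is larch, which adds 20 points, against 13 points for cedar and 1 point for birch.

    partner + catalyst + right-handed substrate → catalyst + right-handed product (k = 0.0122 /M²/s)
    partner + catalyst + left-handed substrate → catalyst + left-handed product (k = 0.943 /M²/s)
    solid reagent ⇌ partner, rate k3*(cs3 - [partner]) while solid is left; crystals form when [partner] > cs3 (solubility = 16.0 mM, k = 5.63 × 10⁻⁵ /s)
    catalyst ⇌ dormant form (K = 0.512, k = 1.00 × 10⁻⁵ /s)
    catalyst + added ligand ⇌ idle complex, settled at all times (K = 6210 /M)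

In this flask the partner is made 1.23 times faster than it is used at 0.759 d, and 1.03 times faster at 4.00 d, each step taken net. It stands at 0.0148 M at 2.00 d and 0.0151 M at 4.00 d. My 0.796 half-lives meant 57.6% of the charged left-handed substrate remaining, and the flask keeps 57%. Left until 6.0 d, the flask has 1.19 half-lives behind it, which gives 28.1% left-handed product. Computed, that flask holds 28.9% left-handed product.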